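Readings and results were computed from invented constants, noise included.

Zeta is charged 0.100 M richer in incoming ligand than eta, and at 8.00 d it holds more complex with three exchanged, crystals counted, than eta does: 34.5 % against 28.3 %. I want to know what these two runs share.

| setting | gamma | eta | zeta | north-west | south | south-west |
|---|---|---|---|---|---|---|
| starting complex | 0.40 M | 0.40 M | 0.40 M | 0.40 M | 0.40 M | 0.40 M |
| incoming ligand | 0.67 M | 0.82 M | 0.92 M | 0.600 M | 1.00 M | 1.20 M |
| leaving ligand | 0.80 M | 0.80 M | 0.80 M | 0.800 M | 0.800 M | 0.800 M |
| protic impurity | 0.12 M | 0.12 M | 0.12 M | 0.120 M | 0.120 M | 0.120 M |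
| remark | run made earlier | run made earlier | run made earlier |  |  |  |
| time |  |  |  | 10 d | 10 d | 10 d |

- gamma (time / d: complex with one exchanged / %, complex with three exchanged / %): 1.25: 51.0, 10.4; 3.00: 48.3, 13.4; 4.00: 47.1, 14.3; 6.00: 45.7, 16.3; 8.00: 45.9, 16.0
- eta (time / d: complex with one exchanged / %, complex with three exchanged / %): 0.625: 48.3, 9.5; 1.67: 46.6, 16.4; 3.00: 41.7, 22.2; 5.00: 38.5, 25.0; 8.00: 36.2, 28.3
- zeta (time / d: complex with one exchanged / %, complex with three exchanged / %): 0.625: 49.3, 10.1; 1.04: 47.0, 15.7; 2.08: 40.8, 24.8; 4.00: 34.1, 31.1; 8.00: 30.0, 34.5

(standard deviation of a reading: 0.5 percentage points)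

- complex with three exchanged is meant together with its crystals
- solid, in amounts per volume of the solution: crystals
- on the list of suspects stand: starting complex + incoming ligand <-> leaving ligand + complex with one exchanged; complex with one exchanged + incoming ligand <-> leaving ligand + complex with two exchanged; complex with two exchanged + incoming ligand <-> leaving ligand + complex with three exchanged; crystals <-> complex with three exchanged; protic impurity + starting complex -> quenched substrate

- amount of complex with one exchanged at the end, in percent of the starting complex charged, for each flask in turn (north-west, south, south-west)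

I take the protic impurity to consume its 0.12 M of the 0.40 M starting complex, which leaves E = 0.280 M exchangeable. I count that as carrying one incoming ligand on average, and each C (complex with three exchanged, in M) as carrying two more. The uptake is then u = E + 2C, the free incoming ligand X is its charge minus u, and the free leaving ligand L is its charge plus u.

With A as complex with one exchanged in M, I reckon S = A(X/L) squared, a mass-action quotient, from the last readings. Gamma gives 0.00864 M, eta 0.00834 M and zeta 0.00865 M. I carry the zeta value as the crystal quotient. Zeta holds twice the C of gamma, yet S stays level. I read that as crystals holding dissolved C at one level, so the extra ligand goes into crystals. The rule needs crystals, and north-west is charged with less incoming ligand than any earlier run, so I draw no number for it from S.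

For south I keep A + C at zeta's 0.258 M. Zeta's ratio X/L, 0.268, gives A = 0.0885 M. The ratio belonging to that A gives 0.112 M. The answer lies between, and I take the middle, 25.1 %.

The forecast says 50.3 %, 25.5 % and 16.5 %, on the ground that “crystals fix dissolved three-exchanged”, and its south value differs a little from my middle.

The flasks give 48.9 %, 25.7 % and 17.6 %.

    starting complex + incoming ligand ⇌ leaving ligand + complex with one exchanged (K = 52.5, k = 6.26 × 10⁻⁵ L mol⁻¹ s⁻¹)
    complex with one exchanged + incoming ligand ⇌ leaving ligand + complex with two exchanged (K = 0.450, k = 3.91 × 10⁻⁵ L mol⁻¹ s⁻¹)
    complex with two exchanged + incoming ligand ⇌ leaving ligand + complex with three exchanged (K = 14.9, k = 5.38 × 10⁻⁵ L mol⁻¹ s⁻¹)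
    crystals ⇌ complex with three exchanged, rate k4*(cs4 - [complex with three exchanged]) while solid is left; crystals form when [complex with three exchanged] > cs4 (solubility = 0.0510 M, k = 2.81 × 10⁻⁴ s⁻¹)
    protic impurity + starting complex → quenched substrate (k = 3.13 × 10⁻⁴ L mol⁻¹ s⁻¹)

North-west ends with 0 % crystals at 10.0 d, while south holds 27.4 %. From what stands in south at 10.0 d, S comes to 0.00785 M. In south-west, the quotient 0.00865 M with the ligands standing there gives A as 19.7 % of the charge, and the flask holds 17.6 %.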